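**Plan**
- Retrosynthetic cuts, in order: C8–C1″ (side-chain CH2 to ring A, Negishi coupling); the two O-benzyl bonds and the 5-O-methyl bond (BCl3); C4–C4a (aryl–acyl bond that closes ring C; bromine–lithium exchange, Parham cyclization); O1–C8a (SNAr); C2–C3 (acetate aldol); in the side chain C2″–C3″ (dienolate prenylation).
- Forward order: ring B aldehyde → (S)-3-hydroxy acid → aryl ether to a dibromo ring A → ring C closed → phenols unmasked → lavandulyl chain joined last, after every acidic or strongly basic step.
- Enabling feature: O1 sits on C8a, whose two ortho carbons C4a and C8 must carry the acyl carbon C4 and the side-chain CH2. In a 2,6-dibromo-3,5-dimethoxyphenyl ether these two carbons are equivalent by rotation about the O1–aryl bond, and C4 lies three atoms from O1 (O1–C2–C3–C4). An aryllithium at either C–Br carbon therefore closes the six-membered ring C, and the bromine that remains is by necessity at C8.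
- Stereochemistry: C2 comes from a chiral-acetate aldol addition ((S)-2-hydroxy-1,2,2-triphenylethyl acetate) and is retained, since no later step breaks a bond to it. C2″ comes from an Evans-type alkylation on (S)-4-benzyl-2-oxazolidinone.

Key step: step 6

Remark: the side chain needs the geometry of (S)-lavandulol (the descriptor becomes R once CH2OH is replaced by CH2–aryl), so this alcohol is made by auxiliary control and not bought.

**Step 1**
Reactants: 1 2,6-dihydroxybenzaldehyde
Product: 2 2,6-bis(benzyloxy)benzaldehyde
Conditions: BnBr (2.3 equiv), K2CO3, DMF, 60 °C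
Reagents that add atoms: benzyl bromide, BrCc1ccccc1
Why: Williamson ether synthesis, in which K2CO3 in warm DMF deprotonates both aldehyde-hydrogen-bonded phenols and benzyl bromide alkylates them, giving ethers that should survive amide bases, alkoxides and n-BuLi at low temperature and that BCl3 removes in step 7.

**Step 2**
Reactants: 2 2,6-bis(benzyloxy)benzaldehyde; 3 (S)-2-hydroxy-1,2,2-triphenylethyl acetate
Product: 5 (S)-2-hydroxy-1,2,2-triphenylethyl (S)-3-[2,6-bis(benzyloxy)phenyl]-3-hydroxypropanoate, via dilithium acetate enolate 4 (not isolated)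
Conditions: LiN(i-Pr)2 (2.1 equiv), THF, −78 → 0 °C; then 2, −100 °C; then AcOH
Reagents that add atoms: none
Why: Acetate aldol addition of a chiral ester enolate, in which the bulky (S)-2-hydroxy-1,2,2-triphenylethyl group of dilithium enolate 4 shields one face so that the new carbinol centre (the later C2) should form as S (the R reagent is known to give R 3-hydroxy acids), and the minor diastereomer should be removable by crystallisation of 5.

**Step 3**
Reactants: 5 aldol adduct
Product: 6 (S)-3-[2,6-bis(benzyloxy)phenyl]-3-hydroxypropanoic acid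
Conditions: KOH, MeOH/H2O, 65 °C; then 1 M HCl to pH 2
Reagents that add atoms: potassium hydroxide, [K+].[OH-]
Why: Ester saponification, in which hydroxide cleaves the hindered secondary ester, the resulting carboxylate resists retro-aldol cleavage, the carbinol centre is untouched and the chiral diol separates for reuse.

**Step 4**
Reactants: 7 1-fluoro-3,5-dimethoxybenzene
Product: 8 2,4-dibromo-3-fluoro-1,5-dimethoxybenzene
Conditions: N-bromosuccinimide (2.05 equiv), MeCN, 0 °C → rt
Reagents that add atoms: N-bromosuccinimide, O=C1CCC(=O)N1Br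
Why: Electrophilic aromatic bromination, in which each carbon next to fluorine is ortho to one methoxy group and para to the other and is less hindered than the carbon between the two methoxy groups (as with 5-substituted resorcinol dimethyl ethers), so two equivalents of reagent should give the 2,4-dibromide.

**Step 5**
Reactants: 6 (S)-3-[2,6-bis(benzyloxy)phenyl]-3-hydroxypropanoic acid; 8 2,4-dibromo-3-fluoro-1,5-dimethoxybenzene
Product: 10 (S)-3-[2,6-bis(benzyloxy)phenyl]-3-(2,6-dibromo-3,5-dimethoxyphenoxy)propanoic acid, via dipotassium alkoxide carboxylate 9 (not isolated)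
Conditions: KN(SiMe3)2 (2.1 equiv), THF, 0 °C; then 8, DMPU, 50 °C; then 1 M HCl to pH 3
Reagents that add atoms: none
Why: Nucleophilic aromatic substitution (SNAr) of fluoride, in which the alkoxide of dianion 9 attacks the C–F carbon (Meisenheimer intermediate stabilised by two ortho bromines), no hydrogen ortho to a halogen allows an aryne path, the dianion cannot undergo retro-aldol or E1cB reactions, and the S configuration is retained because no bond to the carbinol carbon is broken.

**Step 6**
Reactants: 10 (S)-3-[2,6-bis(benzyloxy)phenyl]-3-(2,6-dibromo-3,5-dimethoxyphenoxy)propanoic acid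
Product: 13 (S)-2-[2,6-bis(benzyloxy)phenyl]-8-bromo-5,7-dimethoxychroman-4-one, via aryllithium lithium carboxylate 11 (not isolated), via dilithium gem-diolate 12 (not isolated)
Conditions: n-BuLi (2.1 equiv), THF/Et2O/pentane, −100 → −78 °C; then AcOH (3 equiv), −78 °C
Reagents that add atoms: none
Why: The first equivalent of n-BuLi forms the lithium carboxylate and the second performs bromine–lithium exchange at one of the two C–Br carbons ortho to O1 (fast at −100 °C, helped by the flanking oxygens); aryllithium 11 then adds to the carboxylate carbon C4 through a six-membered transition state to give the dilithium gem-diolate 12, which becomes the ketone only on the acetic acid quench, so the flavanone never meets base. The closest known reaction type is the Parham cyclization of bromoaryl-tethered carboxylic acids and amides to benzo-fused ketones, including chroman-4-ones from 2-bromophenyl ethers of 3-hydroxy acid derivatives. Ring C is closed in the 6-exo-trig mode by the C4–C4a bond. No stereocentre is created, and C2 is carried through unchanged because neither the exchange nor the addition touches it and its hydrogen is not acidic enough to be removed at this temperature. Regioselectivity needs no control: the two bromines are interchanged by rotation about the O1–aryl bond, so exchange of either gives the same product, and the surviving bromine sits at C8 between O1 and the C7 methoxy group. Chemoselectivity (exchange before attack of n-BuLi on the carboxylate or on the second bromine, cyclization before proton transfer from C3) rests on the low temperature, the stoichiometry and the poor acidity of the α-hydrogens of a carboxylate salt.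

**Step 7**
Reactants: 13 (S)-2-[2,6-bis(benzyloxy)phenyl]-8-bromo-5,7-dimethoxychroman-4-one
Product: 15 (S)-8-bromo-2-(2,6-dihydroxyphenyl)-5-hydroxy-7-methoxychroman-4-one, via tris(dichloroboryl) ether 14 (not isolated)
Conditions: BCl3 (6 equiv), C6HMe5 (5 equiv), CH2Cl2, −78 → −10 °C; then pH 7 phosphate buffer
Reagents that add atoms: none
Why: Lewis acid ether cleavage, in which BCl3 removes the benzyl ethers at −78 °C while pentamethylbenzene traps the benzyl cations away from the electron-rich rings, and on warming the boron chelate between C4=O and the peri oxygen cleaves only the 5-O-methyl group (the non-chelated 7-methoxy group stays); the step is run before any alkene is present and kept cold to protect the C2–O1 bond.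

**Step 8**
Reactants: 16 (S)-4-benzyl-2-oxazolidinone
Product: 18 (S)-4-benzyl-3-(3-methylbut-2-enoyl)oxazolidin-2-one, via lithium oxazolidinonide 17 (not isolated)
Conditions: n-BuLi, THF, −78 °C; then 3-methylbut-2-enoyl chloride
Reagents that add atoms: 3-methylbut-2-enoyl chloride, CC(C)=CC(=O)Cl
Why: N-Acylation of the lithiated oxazolidinone (attachment of the Evans auxiliary) by the acid chloride at −78 °C, which should not touch the conjugated alkene.

**Step 9**
Reactants: 18 (S)-4-benzyl-3-(3-methylbut-2-enoyl)oxazolidin-2-one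
Product: 20 (S)-4-benzyl-3-[(S)-5-methyl-2-(prop-1-en-2-yl)hex-4-enoyl]oxazolidin-2-one, via sodium dienolate 19 (not isolated)
Conditions: NaN(SiMe3)2 (1.05 equiv), THF, −78 °C; then 1-bromo-3-methylbut-2-ene, −78 → −40 °C
Reagents that add atoms: 1-bromo-3-methylbut-2-ene, CC(C)=CCBr
Why: Evans-type auxiliary-controlled alkylation of an extended enolate, in which γ-deprotonation gives the chelated Z dienolate 19 that reacts at the α-carbon with the allylic bromide on the face opposite the benzyl group, creating the S centre (same facial sense as the allylation of the propionyl imide of this auxiliary) and moving the double bond out of conjugation to form the isopropenyl group.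

**Step 10**
Reactants: 20 alkylated imide
Product: 21 (S)-5-methyl-2-(prop-1-en-2-yl)hex-4-en-1-ol ((S)-lavandulol)
Conditions: LiBH4, H2O (1.1 equiv), Et2O, 0 °C; then H2O
Reagents that add atoms: none
Why: Reductive cleavage of the N-acyl oxazolidinone with LiBH4, in which hydride attacks the exocyclic carbonyl under conditions too mild to epimerise or reconjugate the α-vinyl centre, giving the primary alcohol and the recovered auxiliary.

**Step 11**
Reactants: 21 (S)-lavandulol
Product: 22 (S)-1-iodo-5-methyl-2-(prop-1-en-2-yl)hex-4-ene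
Conditions: I2, PPh3, imidazole, CH2Cl2, 0 °C
Reagents that add atoms: iodine, II
Why: Appel-type iodination, in which iodide displaces the alkoxyphosphonium group by SN2 at the primary carbon and leaves the neighbouring stereocentre and both alkenes untouched.

**Step 12**
Reactants: 15 (S)-8-bromo-2-(2,6-dihydroxyphenyl)-5-hydroxy-7-methoxychroman-4-one; 22 (S)-1-iodo-5-methyl-2-(prop-1-en-2-yl)hex-4-ene
Product: 26 Exiguaflavanone B, (2S)-2-(2,6-dihydroxyphenyl)-5-hydroxy-7-methoxy-8-[(2R)-5-methyl-2-(prop-1-en-2-yl)hex-4-en-1-yl]chroman-4-one, via tris(trimethylsilyl) ether 23 (not isolated), via lavandulylzinc iodide 24 (not isolated), via coupled tris(trimethylsilyl) ether 25 (not isolated)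
Conditions: 15: N,O-bis(trimethylsilyl)acetamide, THF, 45 °C; 22: Zn dust, LiCl, THF, 30 °C; then Pd(OAc)2 (5 mol %), SPhos (10 mol %), THF, 25–45 °C; then aq citric acid, THF, 0 °C
Reagents that add atoms: none
Why: Negishi cross-coupling of a primary alkylzinc iodide with an aryl bromide, in which the phenols are masked in the flask as trimethylsilyl ethers so that they do not protonate 24, the bulky electron-rich biarylphosphine on zerovalent palladium should allow oxidative addition at the C8–Br bond flanked by two oxygens and reductive elimination ahead of β-hydride elimination, the ketone and both stereocentres are not involved, and mild aqueous acid removes the silyl groups.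

**Compound list**
1 | 2,6-dihydroxybenzaldehyde | O=Cc1c(O)cccc1O | starting material
2 | 2,6-bis(benzyloxy)benzaldehyde | O=Cc1c(OCc2ccccc2)cccc1OCc1ccccc1 | intermediate
3 | (S)-2-hydroxy-1,2,2-triphenylethyl acetate | CC(=O)O[C@@H](c1ccccc1)C(O)(c1ccccc1)c1ccccc1 | starting material
4 | dilithium enolate of 3 (not isolated) | [Li]OC(=C)O[C@@H](c1ccccc1)C(O[Li])(c1ccccc1)c1ccccc1 | intermediate
5 | (S)-2-hydroxy-1,2,2-triphenylethyl (S)-3-[2,6-bis(benzyloxy)phenyl]-3-hydroxypropanoate | O[C@H](c1c(OCc2ccccc2)cccc1OCc1ccccc1)CC(=O)O[C@@H](c1ccccc1)C(O)(c1ccccc1)c1ccccc1 | intermediate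
6 | (S)-3-[2,6-bis(benzyloxy)phenyl]-3-hydroxypropanoic acid | O[C@H](c1c(OCc2ccccc2)cccc1OCc1ccccc1)CC(=O)O | intermediate
7 | 1-fluoro-3,5-dimethoxybenzene | COc1cc(F)cc(OC)c1 | starting material
8 | 2,4-dibromo-3-fluoro-1,5-dimethoxybenzene | COc1cc(OC)c(Br)c(F)c1Br | intermediate
9 | dipotassium alkoxide carboxylate of 6 (not isolated) | [K+].[K+].[O-][C@H](c1c(OCc2ccccc2)cccc1OCc1ccccc1)CC(=O)[O-] | intermediate
10 | (S)-3-[2,6-bis(benzyloxy)phenyl]-3-(2,6-dibromo-3,5-dimethoxyphenoxy)propanoic acid | COc1cc(OC)c(Br)c(O[C@H](c2c(OCc3ccccc3)cccc2OCc2ccccc2)CC(=O)O)c1Br | intermediate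
11 | lithium (S)-3-[2,6-bis(benzyloxy)phenyl]-3-(2-bromo-6-lithio-3,5-dimethoxyphenoxy)propanoate (not isolated) | [Li]c1c(OC)cc(OC)c(Br)c1O[C@H](c1c(OCc2ccccc2)cccc1OCc1ccccc1)CC(=O)O[Li] | intermediate
12 | dilithium gem-diolate of 13, (S)-2-[2,6-bis(benzyloxy)phenyl]-8-bromo-5,7-dimethoxychroman-4,4-diolate (not isolated) | COc1cc(OC)c2c(c1Br)O[C@H](c1c(OCc3ccccc3)cccc1OCc1ccccc1)CC2(O[Li])O[Li] | intermediate
13 | (S)-2-[2,6-bis(benzyloxy)phenyl]-8-bromo-5,7-dimethoxychroman-4-one | COc1cc(OC)c2c(c1Br)O[C@H](c1c(OCc3ccccc3)cccc1OCc1ccccc1)CC2=O | intermediate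
14 | tris(dichloroboryl) ether of 15 (not isolated) | COc1cc(OB(Cl)Cl)c2c(c1Br)O[C@H](c1c(OB(Cl)Cl)cccc1OB(Cl)Cl)CC2=O | intermediate
15 | (S)-8-bromo-2-(2,6-dihydroxyphenyl)-5-hydroxy-7-methoxychroman-4-one | COc1cc(O)c2c(c1Br)O[C@H](c1c(O)cccc1O)CC2=O | intermediate
16 | (S)-4-benzyl-2-oxazolidinone | O=C1N[C@@H](Cc2ccccc2)CO1 | starting material
17 | lithium salt of 16 (not isolated) | [Li]N1[C@@H](Cc2ccccc2)COC1=O | intermediate
18 | (S)-4-benzyl-3-(3-methylbut-2-enoyl)oxazolidin-2-one | CC(C)=CC(=O)N1[C@@H](Cc2ccccc2)COC1=O | intermediate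
19 | sodium Z dienolate of 18 (not isolated) | C=C(C)/C=C(\O[Na])N1[C@@H](Cc2ccccc2)COC1=O | intermediate
20 | (S)-4-benzyl-3-[(S)-5-methyl-2-(prop-1-en-2-yl)hex-4-enoyl]oxazolidin-2-one | C=C(C)[C@H](CC=C(C)C)C(=O)N1[C@@H](Cc2ccccc2)COC1=O | intermediate
21 | (S)-5-methyl-2-(prop-1-en-2-yl)hex-4-en-1-ol ((S)-lavandulol) | C=C(C)[C@H](CC=C(C)C)CO | intermediate
22 | (S)-1-iodo-5-methyl-2-(prop-1-en-2-yl)hex-4-ene | C=C(C)[C@H](CC=C(C)C)CI | intermediate
23 | tris(trimethylsilyl) ether of 15 (not isolated) | COc1cc(O[Si](C)(C)C)c2c(c1Br)O[C@H](c1c(O[Si](C)(C)C)cccc1O[Si](C)(C)C)CC2=O | intermediate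
24 | [(S)-5-methyl-2-(prop-1-en-2-yl)hex-4-en-1-yl]zinc iodide (not isolated) | C=C(C)[C@H](CC=C(C)C)C[Zn]I | intermediate
25 | tris(trimethylsilyl) ether of 26 (not isolated) | C=C(C)[C@H](CC=C(C)C)Cc1c(OC)cc(O[Si](C)(C)C)c2c1O[C@H](c1c(O[Si](C)(C)C)cccc1O[Si](C)(C)C)CC2=O | intermediate
26 | Exiguaflavanone B | C=C(C)[C@H](CC=C(C)C)Cc1c(OC)cc(O)c2c1O[C@H](c1c(O)cccc1O)CC2=O | target

**Count and risks**
Total: 12 steps. Longest linear sequence: 7 steps (1, 2, 3, 5, 6, 7, 12); the side-chain branch (8–11) and the ring A branch (4) join it at steps 12 and 5.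

Step 5. The hindered secondary alkoxide may add too slowly to a carbon flanked by two bromines, so that decomposition of the fluoroarene or displacement of bromide competes. The fallback reverses the polarity (Mitsunobu reaction with inversion); it sets out from 2 and 8 and comes back at 10. (R)-2-Hydroxy-1,2,2-triphenylethyl acetate is doubly lithiated to its dilithium enolate F1 and added to 2 as in step 2 to give (R)-2-hydroxy-1,2,2-triphenylethyl (R)-3-[2,6-bis(benzyloxy)phenyl]-3-hydroxypropanoate F2. K2CO3 in methanol transesterifies this to methyl (R)-3-[2,6-bis(benzyloxy)phenyl]-3-hydroxypropanoate F3. Fluoroarene 8 is converted with KOH in DMSO/H2O into 2,6-dibromo-3,5-dimethoxyphenol F4. F3 and the acidic phenol F4 are joined with PPh3 and diisopropyl azodicarboxylate in toluene, with inversion, to methyl (S)-3-[2,6-bis(benzyloxy)phenyl]-3-(2,6-dibromo-3,5-dimethoxyphenoxy)propanoate F5. LiOH in THF/H2O at 0 °C then gives 10.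

Step 6. Proton transfer from C3 to the aryllithium followed by loss of the aryloxide, exchange of the second bromine, or sluggish addition to the carboxylate may erode the cyclization. The fallback closes the same bond by electrophilic substitution; it sets out from 7 and 9 and comes back at 13. Compound 7 is brominated with one equivalent of N-bromosuccinimide to 2-bromo-1-fluoro-3,5-dimethoxybenzene F6. SNAr with dianion 9 (DMPU, 80 °C) gives (S)-3-[2,6-bis(benzyloxy)phenyl]-3-(2-bromo-3,5-dimethoxyphenoxy)propanoic acid F7. 1-Chloro-N,N,2-trimethylprop-1-en-1-amine converts this under neutral conditions into (S)-3-[2,6-bis(benzyloxy)phenyl]-3-(2-bromo-3,5-dimethoxyphenoxy)propanoyl chloride F8. SnCl4 with 2,6-di-tert-butylpyridine in CH2Cl2 at −78 °C then effects intramolecular Friedel–Crafts acylation at the only free carbon ortho to O1, giving 13; the price is exposure of the benzylic ether to a Lewis acid.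

Step 12. Slow oxidative addition at the doubly flanked C8–Br bond, β-hydride elimination or isomerisation of the alkylpalladium, or premature loss of silyl groups with protonation of the zinc reagent may lower the coupling. The fallback is a nickel-catalysed reductive cross-electrophile coupling that needs no preformed organozinc; it sets out from 23 and 22 and comes back at 25. Silyl ether 23 and iodide 22 are coupled directly with NiI2, 4,4′-di-tert-butyl-2,2′-bipyridine and Zn in N,N-dimethylacetamide, and the same citric acid work-up gives 26.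

**Further compounds**
F1 | step 5 | dilithium enolate of (R)-2-hydroxy-1,2,2-triphenylethyl acetate | [Li]OC(=C)O[C@H](c1ccccc1)C(O[Li])(c1ccccc1)c1ccccc1
F2 | step 5 | (R)-2-hydroxy-1,2,2-triphenylethyl (R)-3-[2,6-bis(benzyloxy)phenyl]-3-hydroxypropanoate | O[C@@H](c1c(OCc2ccccc2)cccc1OCc1ccccc1)CC(=O)O[C@H](c1ccccc1)C(O)(c1ccccc1)c1ccccc1
F3 | step 5 | methyl (R)-3-[2,6-bis(benzyloxy)phenyl]-3-hydroxypropanoate | O[C@@H](c1c(OCc2ccccc2)cccc1OCc1ccccc1)CC(=O)OC
F4 | step 5 | 2,6-dibromo-3,5-dimethoxyphenol | COc1cc(OC)c(Br)c(O)c1Br
F5 | step 5 | methyl (S)-3-[2,6-bis(benzyloxy)phenyl]-3-(2,6-dibromo-3,5-dimethoxyphenoxy)propanoate | COc1cc(OC)c(Br)c(O[C@H](c2c(OCc3ccccc3)cccc2OCc2ccccc2)CC(=O)OC)c1Br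
F6 | step 6 | 2-bromo-1-fluoro-3,5-dimethoxybenzene | COc1cc(F)c(Br)c(OC)c1
F7 | step 6 | (S)-3-[2,6-bis(benzyloxy)phenyl]-3-(2-bromo-3,5-dimethoxyphenoxy)propanoic acid | COc1cc(OC)c(Br)c(O[C@H](c2c(OCc3ccccc3)cccc2OCc2ccccc2)CC(=O)O)c1
F8 | step 6 | (S)-3-[2,6-bis(benzyloxy)phenyl]-3-(2-bromo-3,5-dimethoxyphenoxy)propanoyl chloride | COc1cc(OC)c(Br)c(O[C@H](c2c(OCc3ccccc3)cccc2OCc2ccccc2)CC(=O)Cl)c1
F0 | step 12 | none | none
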